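The route rests on cutting the C1–C8 bond of the six-membered ring C1–C8–C7–C6–C5–C9. C1, the bridgehead that carries the isobutyryl group between the C9 and C2 ketones, is the central carbon of a β-tricarbonyl and so an enol nucleophile; the gem-dimethyl carbon C8 is a latent tertiary cation. The key step is a formic-acid-mediated cation–olefin closure of a dearomatised acylphloroglucinol whose C5 bears prenyl and a lavandulyl chain and whose C3 is already quaternary (acetoxy, prenyl). It should give a bicyclo[3.3.1]nonanetrione in one operation. Removal of the acetate then triggers an α-ketol ring contraction to the bicyclo[3.2.1]octane, and side-chain oxidation finishes the target.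

Key step: step 5

Atom labels: C1 = bridgehead bearing the isobutyryl group; C2 = ring ketone next to C1; C3 = carbon that ends as the exocyclic enone carbonyl; C4 = carbinol carbon; C5 = prenylated bridgehead; C6 = CH2; C7 = CH(prenyl); C8 = CMe2; C9 = bridging ketone. The same labels are used for the corresponding carbons of the monocyclic precursors.

Assumption: (S)-lavandulol is taken as a purchasable enantiopure building block (failing that, it follows from commercial racemic lavandulol by one lipase-mediated kinetic resolution).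

Remark: C3 is carried as a mixture of both epimers from step 4 to step 6 (SMILES written without a descriptor there); this centre becomes a carbonyl carbon in step 6.

Step 1
Reactants: 1 phlorisobutyrophenone [2-methyl-1-(2,4,6-trihydroxyphenyl)propan-1-one]; 2 prenyl bromide (1-bromo-3-methylbut-2-ene)
Product: 3 deoxycohumulone [2-methyl-1-[2,4,6-trihydroxy-3,5-bis(3-methylbut-2-en-1-yl)phenyl]propan-1-one]
Conditions: 2 (2.1 equiv), 10% aq KOH, 0 °C to rt; then dilute HCl
Reagents that add atoms: none
Why: Twofold electrophilic C-prenylation of the phloroglucinolate at its two free ring carbons (aqueous alkali favours C- over O-alkylation of the ambident anion); no stereocentre is formed.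

Step 2
Reactants: 4 (S)-lavandulol [(2S)-5-methyl-2-(prop-1-en-2-yl)hex-4-en-1-ol]
Product: 5 (2S)-5-methyl-2-(prop-1-en-2-yl)hex-4-en-1-yl trifluoromethanesulfonate
Conditions: Tf2O, 2,6-lutidine, CH2Cl2, −78 °C; filtered cold through silica with pentane and used at once
Reagents that add atoms: triflic anhydride, O=S(=O)(OS(=O)(=O)C(F)(F)F)C(F)(F)F
Why: O-Sulfonylation of the primary alcohol gives an electrophile reactive enough for the hindered C-alkylation that follows; the C7 stereocentre is not touched.

Step 3
Reactants: 3 deoxycohumulone; 5 (S)-lavandulyl triflate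
Product: 6 (6S)-3,5-dihydroxy-2-(2-methylpropanoyl)-4,6-bis(3-methylbut-2-en-1-yl)-6-[(2R)-5-methyl-2-(prop-1-en-2-yl)hex-4-en-1-yl]cyclohexa-2,4-dien-1-one
Conditions: LiN(SiMe3)2 (3 equiv), THF, −78 °C; then 5, −78 to 0 °C; 1 M HCl; preparative HPLC
Reagents that add atoms: none
Why: Alkylative dearomatisation (SN2 attack of one of the two equivalent prenylated ring carbons of the lithium phloroglucinolate on the primary triflate, the lithium counter-ion in THF favouring C-alkylation) creates the quaternary C5; the remote C7 centre gives no facial bias, so both C5 epimers should form and the (6S)-epimer 6 is isolated before the ring closure, so that C5 and C7 together fix the absolute configuration of everything that follows.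

Step 4
Reactants: 6 dearomatised lavandulyl triketone
Product: 7 (6R)-4-acetoxy-3-hydroxy-2-(2-methylpropanoyl)-4,6-bis(3-methylbut-2-en-1-yl)-6-[(2R)-5-methyl-2-(prop-1-en-2-yl)hex-4-en-1-yl]cyclohex-2-ene-1,5-dione (both C4 epimers of this ring numbering, i.e. both C3 epimers)
Conditions: Pb(OAc)4 (tetravalent lead), AcOH/CH2Cl2, 0 °C
Reagents that add atoms: lead tetraacetate Pb(OAc)4, CC(=O)O[Pb](OC(C)=O)(OC(C)=O)OC(C)=O
Why: Wessely-type acetoxylation at C3, the electron-rich enol carbon of the 2-alkyl-1,3-dione (C1 is deactivated by three carbonyls), makes C3 quaternary; both C3 epimers should form and are used together.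

Step 5
Reactants: 7 C3-acetoxy triketone
Product: 8 (1R,5R,7R)-3-acetoxy-8,8-dimethyl-3,5,7-tris(3-methylbut-2-en-1-yl)-1-(2-methylpropanoyl)bicyclo[3.3.1]nonane-2,4,9-trione (both C3 epimers)
Conditions: HCO2H (neat), rt
Reagents that add atoms: none
Why: Formic acid protonates the 1,1-disubstituted alkene of the lavandulyl chain in the Markovnikov sense to the tertiary C8 cation, which is captured by C1, the enol carbon of the 2-acyl-1,3-dione, forming the C1–C8 bond and, after loss of the enol proton, the trione 8. The closest known reaction type is the Brønsted-acid-mediated biomimetic cationic cyclisation of dearomatised lavandulyl acylphloroglucinols to bicyclo[3.3.1]nonane-2,4,9-triones, an intramolecular hydroalkylation of an alkene by a 1,3-dicarbonyl enol. The six-membered ring C1–C8–C7–C6–C5–C9 closes in a 6-(enolendo)-exo-trig mode through a chair. C1 is set by C5, because the three-atom tether C6–C7–C8 can bridge only the ring face that carries C6, and the C7 centre from 4 then places its prenyl group equatorial (exo), which is the matched pairing with the C5 configuration of 7. The step needs C- over O-alkylation and attack at C1 and not at C3: O-alkylation to the tertiary enol ether and formate trapping are reversible in formic acid whereas C–C bond formation is not and leads to a product without an enolised 1,3-dicarbonyl, and C3 is already quaternary so that C1 is the only enolic carbon in a 1,3-relation to C5. The acetate also keeps the C3 oxygen from adding to a protonated prenyl group, and because a single C5 epimer is used, any loss of C7 integrity can only give a separable diastereomer, not the enantiomer.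

Step 6
Reactants: 8 bicyclic acetoxy trione
Product: 10 (1S,3R,5R,7S)-7-hydroxy-4,4-dimethyl-1,3-bis(3-methylbut-2-en-1-yl)-7-(4-methylpent-3-enoyl)-5-(2-methylpropanoyl)bicyclo[3.2.1]octane-6,8-dione, via tertiary alcohol 9 (not isolated)
Conditions: K2CO3 (cat.), MeOH, 0 °C to rt
Reagents that add atoms: none
Why: Methanolysis of the activated tertiary acetate frees alcohol 9, whose α-ketol (acyloin) rearrangement moves the C2 acyl arm from C3 to C4 (ring contraction, C3 becoming the exocyclic ketone) and relieves the transannular strain between the quaternary C3 and C7; the shift is reversible and should settle on the isomer with the carbinol next to the less crowded C5, the bulky acyl group on the face that looks at C9 and the hydroxyl under the three-carbon bridge, which is the C4 configuration of the target.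

Step 7
Reactants: 10 ring-contracted β,γ-unsaturated ketone
Product: 12 (1S,3R,5R,7S)-7-hydroxy-7-[(2E)-4-hydroxy-4-methylpent-2-enoyl]-4,4-dimethyl-1,3-bis(3-methylbut-2-en-1-yl)-5-(2-methylpropanoyl)bicyclo[3.2.1]octane-6,8-dione, via hydroperoxide 11 (not isolated)
Conditions: O2 (1 atm), DBU, P(OEt)3, MeCN, 0 °C to rt
Reagents that add atoms: dioxygen, O=O
Why: The CH2 between the exocyclic ketone and its alkene is the only readily enolisable position, and its dienolate is trapped by triplet oxygen at the γ-carbon (base-mediated autoxidation of a β,γ-unsaturated ketone to the conjugated γ-hydroperoxide 11, the isolated prenyl groups being inert), the phosphite reducing the O–O bond to give the (E)-γ-hydroxy enone.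

Step 8
Reactants: 12 (E)-hydroxy enone
Product: 13 (1S,3R,5R,7S)-7-hydroxy-7-[(2Z)-4-hydroxy-4-methylpent-2-enoyl]-4,4-dimethyl-1,3-bis(3-methylbut-2-en-1-yl)-5-(2-methylpropanoyl)bicyclo[3.2.1]octane-6,8-dione
Conditions: hν (405 nm), thioxanthone (10 mol %), MeCN, rt; recovered 12 recycled
Reagents that add atoms: none
Why: Triplet-sensitised E-to-Z photoisomerisation of the enone at a wavelength that the saturated ketones do not absorb; the Z isomer, held by the hydrogen bond from the tertiary hydroxyl to the enone carbonyl, should accumulate at the photostationary state.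

Compound list
1 | phlorisobutyrophenone, 2-methyl-1-(2,4,6-trihydroxyphenyl)propan-1-one | CC(C)C(=O)c1c(O)cc(O)cc1O | starting material
2 | prenyl bromide, 1-bromo-3-methylbut-2-ene | CC(C)=CCBr | starting material
3 | deoxycohumulone, 2-methyl-1-[2,4,6-trihydroxy-3,5-bis(3-methylbut-2-en-1-yl)phenyl]propan-1-one | CC(C)C(=O)c1c(O)c(CC=C(C)C)c(O)c(CC=C(C)C)c1O | intermediate
4 | (S)-lavandulol, (2S)-5-methyl-2-(prop-1-en-2-yl)hex-4-en-1-ol | OC[C@@H](CC=C(C)C)C(C)=C | starting material
5 | (2S)-5-methyl-2-(prop-1-en-2-yl)hex-4-en-1-yl trifluoromethanesulfonate | O=S(=O)(OC[C@@H](CC=C(C)C)C(C)=C)C(F)(F)F | intermediate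
6 | (6S)-3,5-dihydroxy-2-(2-methylpropanoyl)-4,6-bis(3-methylbut-2-en-1-yl)-6-[(2R)-5-methyl-2-(prop-1-en-2-yl)hex-4-en-1-yl]cyclohexa-2,4-dien-1-one | CC(C)C(=O)C1=C(O)C(CC=C(C)C)=C(O)[C@](CC=C(C)C)(C[C@@H](CC=C(C)C)C(C)=C)C1=O | intermediate
7 | (6R)-4-acetoxy-3-hydroxy-2-(2-methylpropanoyl)-4,6-bis(3-methylbut-2-en-1-yl)-6-[(2R)-5-methyl-2-(prop-1-en-2-yl)hex-4-en-1-yl]cyclohex-2-ene-1,5-dione, both epimers at the acetoxy carbon | CC(C)C(=O)C1=C(O)C(OC(C)=O)(CC=C(C)C)C(=O)[C@](CC=C(C)C)(C[C@@H](CC=C(C)C)C(C)=C)C1=O | intermediate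
8 | (1R,5R,7R)-3-acetoxy-8,8-dimethyl-3,5,7-tris(3-methylbut-2-en-1-yl)-1-(2-methylpropanoyl)bicyclo[3.3.1]nonane-2,4,9-trione, both C3 epimers | CC(C)=CC[C@@H]1C[C@]2(CC=C(C)C)C(=O)[C@@](C(=O)C(C)C)(C(=O)C(OC(C)=O)(CC=C(C)C)C2=O)C1(C)C | intermediate
9 | (1R,5R,7R)-3-hydroxy-8,8-dimethyl-3,5,7-tris(3-methylbut-2-en-1-yl)-1-(2-methylpropanoyl)bicyclo[3.3.1]nonane-2,4,9-trione, both C3 epimers (not isolated) | CC(C)=CC[C@@H]1C[C@]2(CC=C(C)C)C(=O)[C@@](C(=O)C(C)C)(C(=O)C(O)(CC=C(C)C)C2=O)C1(C)C | intermediate
10 | (1S,3R,5R,7S)-7-hydroxy-4,4-dimethyl-1,3-bis(3-methylbut-2-en-1-yl)-7-(4-methylpent-3-enoyl)-5-(2-methylpropanoyl)bicyclo[3.2.1]octane-6,8-dione | CC(C)=CC[C@@H]1C[C@]2(CC=C(C)C)C(=O)[C@@](C(=O)C(C)C)(C(=O)[C@@]2(O)C(=O)CC=C(C)C)C1(C)C | intermediate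
11 | (1S,3R,5R,7S)-7-[(2E)-4-hydroperoxy-4-methylpent-2-enoyl]-7-hydroxy-4,4-dimethyl-1,3-bis(3-methylbut-2-en-1-yl)-5-(2-methylpropanoyl)bicyclo[3.2.1]octane-6,8-dione (not isolated) | CC(C)=CC[C@@H]1C[C@]2(CC=C(C)C)C(=O)[C@@](C(=O)C(C)C)(C(=O)[C@@]2(O)C(=O)/C=C/C(C)(C)OO)C1(C)C | intermediate
12 | (1S,3R,5R,7S)-7-hydroxy-7-[(2E)-4-hydroxy-4-methylpent-2-enoyl]-4,4-dimethyl-1,3-bis(3-methylbut-2-en-1-yl)-5-(2-methylpropanoyl)bicyclo[3.2.1]octane-6,8-dione | CC(C)=CC[C@@H]1C[C@]2(CC=C(C)C)C(=O)[C@@](C(=O)C(C)C)(C(=O)[C@@]2(O)C(=O)/C=C/C(C)(C)O)C1(C)C | intermediate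
13 | (1S,3R,5R,7S)-7-hydroxy-7-[(2Z)-4-hydroxy-4-methylpent-2-enoyl]-4,4-dimethyl-1,3-bis(3-methylbut-2-en-1-yl)-5-(2-methylpropanoyl)bicyclo[3.2.1]octane-6,8-dione | CC(C)=CC[C@@H]1C[C@]2(CC=C(C)C)C(=O)[C@@](C(=O)C(C)C)(C(=O)[C@@]2(O)C(=O)/C=C\C(C)(C)O)C1(C)C | target

Total step count: 8. Longest linear sequence: 7 steps (1 → 3 → 6 → 7 → 8 → 10 → 12 → 13; step 2 is the side branch that makes 5).

Steps most likely to fail

Step 5 (key step). Reversible protonation of the three prenyl groups competes with that of the isopropenyl group, and the cations from the C5 and C3 prenyl groups can also reach C1 through six-membered transition states. The C8 cation may also be lost by elimination toward C7, and bond formation between two fully substituted carbons is slow. The fallback sets out from 7 and closes the ring in two stages that never expose the prenyl groups to strong acid. MHAT hydroalkoxylation (Co(salen) as catalyst, a divalent cobalt complex, with N-fluoro-2,4,6-trimethylpyridinium tetrafluoroborate and (Me2SiH)2O in PhCF3 at rt) selects the 1,1-disubstituted alkene over the trisubstituted ones. It should add the C9 enol oxygen to C8 and give the pyran-fused enol ether F1. Catalytic TMSOTf (CH2Cl2, −78 °C) should then ionise this tertiary alkyl enol ether to the C8 cation and triketonate ion pair, which recombines at C1 (1,3 oxygen-to-carbon shift). The route is rejoined at 8.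

Step 3. O-Alkylation and loss of the triflate by elimination can erode the C-alkylation. Above all, the C5 epimers form without discrimination and may resist chromatographic resolution. The fallback sets out from 3 and 5: the alkylation is run as in step 3, but 6 and its (6R)-epimer F2 are not separated. Acetoxylation as in step 4 then gives 7 together with the (6S)-epimer F3. The hydroalkoxylation described above converts both into pyrans, F1 and its (4aS)-epimer F4. In these, C5 and C7 are 1,3-related on one six-membered ring, so the two should separate on silica gel as cis/trans ring isomers. F1 is then rearranged (TMSOTf, or formic acid as in step 5) and the route is rejoined at 8.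

Step 8. The photostationary state may be poor in the Z isomer, and prolonged irradiation invites secondary photochemistry of the ketones and prenyl groups. The fallback sets out from 12, which is irradiated in methanol with a trace of pyridinium p-toluenesulfonate. The Z isomer is then removed from the photoequilibrium as it forms, by cyclisation to the cyclic methyl ketal F5, a 2-methoxy-2,5-dihydrofuran without an enone chromophore. Mild hydrolysis (AcOH, THF, H2O, rt) should release the (Z)-hydroxy enone, rejoining the route at 13.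

Further compounds
F1 | step 5 | (3R,4aR)-6-acetoxy-2,2-dimethyl-3,4a,6-tris(3-methylbut-2-en-1-yl)-8-(2-methylpropanoyl)-3,4,4a,6-tetrahydro-2H-chromene-5,7-dione, both C6 epimers | CC(C)C(=O)C1=C2OC(C)(C)[C@H](CC=C(C)C)C[C@@]2(CC=C(C)C)C(=O)C(OC(C)=O)(CC=C(C)C)C1=O
F2 | step 3 | (6R)-3,5-dihydroxy-2-(2-methylpropanoyl)-4,6-bis(3-methylbut-2-en-1-yl)-6-[(2R)-5-methyl-2-(prop-1-en-2-yl)hex-4-en-1-yl]cyclohexa-2,4-dien-1-one | CC(C)C(=O)C1=C(O)C(CC=C(C)C)=C(O)[C@@](CC=C(C)C)(C[C@@H](CC=C(C)C)C(C)=C)C1=O
F3 | step 3 | (6S)-4-acetoxy-3-hydroxy-2-(2-methylpropanoyl)-4,6-bis(3-methylbut-2-en-1-yl)-6-[(2R)-5-methyl-2-(prop-1-en-2-yl)hex-4-en-1-yl]cyclohex-2-ene-1,5-dione, both epimers at the acetoxy carbon | CC(C)C(=O)C1=C(O)C(OC(C)=O)(CC=C(C)C)C(=O)[C@@](CC=C(C)C)(C[C@@H](CC=C(C)C)C(C)=C)C1=O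
F4 | step 3 | (3R,4aS)-6-acetoxy-2,2-dimethyl-3,4a,6-tris(3-methylbut-2-en-1-yl)-8-(2-methylpropanoyl)-3,4,4a,6-tetrahydro-2H-chromene-5,7-dione, both C6 epimers | CC(C)C(=O)C1=C2OC(C)(C)[C@H](CC=C(C)C)C[C@]2(CC=C(C)C)C(=O)C(OC(C)=O)(CC=C(C)C)C1=O
F5 | step 8 | 7-hydroxy-7-(2-methoxy-5,5-dimethyl-2,5-dihydrofuran-2-yl)-4,4-dimethyl-1,3-bis(3-methylbut-2-en-1-yl)-5-(2-methylpropanoyl)bicyclo[3.2.1]octane-6,8-dione, core stereocentres as in 13, ketal carbon as a mixture | CC(C)=CC[C@@H]1C[C@]2(CC=C(C)C)C(=O)[C@@](C(=O)C(C)C)(C(=O)[C@@]2(O)C3(OC)C=CC(C)(C)O3)C1(C)C
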